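The epsilon run opens at a decay constant of 0.224 h⁻¹. This constant is the fraction of the electrophile present that reacts per hour, an apparent pseudo-first-order constant: the logarithm of the ratio of two electrophile readings, divided by the time between them.

| flask | electrophile | nucleophile | free base | scavenger | remark | time |
|---|---|---|---|---|---|---|
| epsilon | 0.10 M | 0.74 equiv | 2 equiv | 1.2 equiv | run made earlier |  |
| Thursday's | 0.10 M | 1.10 equiv | 3.00 equiv | 1.20 equiv |  | 30 h |
| Wednesday's | 0.10 M | 1.10 equiv | 4.50 equiv | 1.20 equiv |  | 30 h |
| Sunday's | 0.10 M | 1.10 equiv | 2.00 equiv | 1.20 equiv |  | 30 h |

epsilon run (percent of the electrophile charged)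

| time / h | electrophile / % | target / % |
|---|---|---|
| 0.833 | 83 | 11 |
| 2.00 | 67 | 15 |
| 4.00 | 48 | 15 |
| 6.00 | 35 | 11 |

(readings scatter by 1.5 percentage points)

* part of the electrophile that has reacted at the end, Thursday's
* part of the electrophile that has reacted at the end, Wednesday's
* part of the electrophile that has reacted at the end, Sunday's
* what raising the equivalents of free base from its lowest to its highest value here does to the part of the electrophile that has reacted (changes below 5 percentage points count as none) (it rises / no change / it falls)

- no earlier run changes the charge of free base; that part of a forecast is a guess

The next interval of the epsilon run reads 0.184 h⁻¹, the one after 0.167 h⁻¹, and the last 0.158 h⁻¹: this late decay constant carries the argument. The decay constant of the epsilon run therefore falls by factors of 1.22, 1.10 and 1.06, and the last fall is smaller than the first. Together they make 1.42, a reading that carries the scatter of 1.5 percentage points. Over the last interval the target reading of the epsilon run falls as well, from 15% to 11%.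

My own reckoning holds the late constant of the epsilon run for 30 h, though that run had 0.74 equiv of nucleophile and the three new flasks have 1.10 equiv; this leaves 0.876% of the electrophile. Slowing it once more by the whole factor leaves 3.53%. The two differ by 2.7 points, less than the margin of 5 points. So I expect 96.5% to 99.1% reacted and no change with free base, although no earlier run varies free base, so that part is a guess.

The forecast gives 98.5% for Thursday's, 99.3% for Wednesday's and 97.5% for Sunday's, with the trend no change, and says: “All three runs sit near the ceiling”. Unlike my reckoning, it separates the three flasks.

Thursday's, Wednesday's and Sunday's reach 99.9%, 99.9% and 99.9%, so the change across the free base charges is 0 points: no change, as forecast.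

    electrophile + acid set free ⇌ idle adduct, settled at all times (K = 20.0 M⁻¹)
    acid set free + scavenger → scavenged by-product (k = 0.0290 M⁻¹ s⁻¹)
    electrophile + nucleophile → acid set free + target (k = 9.00 × 10⁻⁴ M⁻¹ s⁻¹)
    electrophile + target → side product (k = 0.00180 M⁻¹ s⁻¹)
    acid set free + free base ⇌ salt of the base, settled at all times (K = 15.0 M⁻¹)
    nucleophile + acid set free ⇌ protonated nucleophile, settled at all times (K = 4600 M⁻¹)

Sunday's, with 0.13% of its electrophile left at 30 h, averaged a decay constant of 0.222 h⁻¹, above the late constant of the epsilon run. A neighbour of Sunday's at 0.025 M electrophile averaged 0.0700 h⁻¹, below it, and kept 12%. In Sunday's at 1.46 h, the rate at which electrophile + nucleophile uses electrophile, over the rate at which electrophile + target uses it, is 1.4, and Sunday's ends with 16.3% target against 83.6% side product.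

The numbers in the tables come from a simulation from invented constants; scatter was added.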